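**Plan**
- Retrosynthesis: cut O1–C2 (pyran ring, phenoxide displacement), then C2–C3 (one-carbon boronate homologation), then C3–C1′ (the union of the two halves). This leaves a ring-A phenethyl carbamate and a ring-B arylboronic ester.
- Ring B: the 1,1-dimethylallyl group at C5′, ortho to 4′-OH, goes back by an aromatic Claisen rearrangement to an O-prenyl ether. 3′-OH comes from an aldehyde (Dakin), and the C1′–B bond from methoxy-directed lithiation.
- Forward: the ring-B boronate (5 steps) and the ring-A carbamate (3 steps) are joined at C3–C1′. The C3–B bond is homologated to C2–OH, O1–C2 is closed by desilylative etherification (pyran ring formed last), and the MOM groups are then removed.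
- Enabling feature: C3 is a benzylic CH on ring B flanked by C4H2 and C2H2–O1. This is the carbon formed when the ring-B aryl migrates from boron to an α-oxygenated carbanion at the end of the ring-A phenethyl unit, and the C3–B bond left behind becomes C2.
- Stereochemistry: the only stereocentre (3R) is set in the key step by (−)-sparteine-mediated lithiation, borylation with retention and 1,2-shift with inversion. No later step touches C3.

Key step: step 9

Remark: the SMILES encodes the (3R)-isoflavan; isoflavan numbering is used (O1, C2, C3, C4; ring A C4a–C8a; ring B C1′–C6′).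
Abbreviations: ArA = 2,4-bis[(triisopropylsilyl)oxy]phenyl; ArB = 2-methoxy-3,4-bis(methoxymethoxy)-5-(2-methylbut-3-en-2-yl)phenyl; Cb = C(O)N(i-Pr)2; pin = pinacolato.

**Step 1**
Reactants: 1 2-hydroxy-6-methoxybenzaldehyde
Product: 2 2-methoxy-6-[(3-methylbut-2-en-1-yl)oxy]benzaldehyde
Conditions: prenyl bromide, K2CO3, DMF, 50 °C
Reagents that add atoms: 1-bromo-3-methylbut-2-ene (prenyl bromide), CC(C)=CCBr
Why: Williamson O-alkylation of the phenoxide with the allylic bromide (SN2) should give the prenyl ether needed for the Claisen rearrangement.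

**Step 2**
Reactants: 2 2-methoxy-6-[(3-methylbut-2-en-1-yl)oxy]benzaldehyde
Product: 4 2-hydroxy-6-methoxy-3-(2-methylbut-3-en-2-yl)benzaldehyde, via ortho-dienone 3 (not isolated)
Conditions: PhNEt2, 190 °C, sealed tube
Reagents that add atoms: none
Why: Aromatic Claisen ([3,3]-sigmatropic) rearrangement should deliver the γ-carbon of the prenyl group to the only unsubstituted ortho position (the other carries CHO), and base-assisted tautomerisation of the dienone should give the phenol, whose hydrogen bond to the aldehyde disfavours abnormal Claisen and cyclisation reactions.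

**Step 3**
Reactants: 4 2-hydroxy-6-methoxy-3-(2-methylbut-3-en-2-yl)benzaldehyde
Product: 6 3-methoxy-6-(2-methylbut-3-en-2-yl)benzene-1,2-diol, via aryl formate 5 (not isolated)
Conditions: 30% aq. H2O2, aq. NaOH, THF, 0 °C → rt, N2; acidic work-up
Reagents that add atoms: hydrogen peroxide, OO
Why: Dakin oxidation (hydroperoxide addition to the ortho-hydroxybenzaldehyde, aryl migration, hydrolysis of the formate) should convert CHO into the 3′-OH, while the unactivated terminal alkene is inert to alkaline H2O2.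

**Step 4**
Reactants: 6 3-methoxy-6-(2-methylbut-3-en-2-yl)benzene-1,2-diol
Product: 7 1-methoxy-2,3-bis(methoxymethoxy)-4-(2-methylbut-3-en-2-yl)benzene
Conditions: NaH, MOMCl, DMF, 0 °C → rt, Ar
Reagents that add atoms: chloromethyl methyl ether (MOMCl), COCCl
Why: Double Williamson etherification should cap the catechol as MOM acetals, which are small enough for the hindered 4′-oxygen and stable to organolithiums and fluoride.

**Step 5**
Reactants: 7 1-methoxy-2,3-bis(methoxymethoxy)-4-(2-methylbut-3-en-2-yl)benzene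
Product: 9 2-[2-methoxy-3,4-bis(methoxymethoxy)-5-(2-methylbut-3-en-2-yl)phenyl]-4,4,5,5-tetramethyl-1,3,2-dioxaborolane, via aryllithium 8 (not isolated)
Conditions: n-BuLi, TMEDA, Et2O, 0 °C → rt; then i-PrOBpin, −78 °C → rt
Reagents that add atoms: 2-isopropoxy-4,4,5,5-tetramethyl-1,3,2-dioxaborolane, CC(C)OB1OC(C)(C)C(C)(C)O1
Why: Directed ortho-metalation should occur at C1′–H, the only ring C–H ortho to an oxygen substituent (both positions ortho to the OMOM groups are substituted, C6′–H lies next to the tert-alkyl group), and the aryllithium is trapped by electrophilic borylation.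

**Step 6**
Reactants: 10 4-bromobenzene-1,3-diol
Product: 11 1-bromo-2,4-bis[(triisopropylsilyl)oxy]benzene
Conditions: TIPSCl, imidazole, DMF, rt
Reagents that add atoms: chlorotriisopropylsilane, CC(C)[Si](Cl)(C(C)C)C(C)C
Why: Silylation of both phenols gives bulky TIPS ethers that tolerate alkyllithiums and suppress ortho-lithiation and silyl migration in steps 7 and 9.

**Step 7**
Reactants: 11 1-bromo-2,4-bis[(triisopropylsilyl)oxy]benzene
Product: 13 2-{2,4-bis[(triisopropylsilyl)oxy]phenyl}ethan-1-ol, via aryllithium 12 (not isolated)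
Conditions: n-BuLi, THF, −78 °C; then ethylene oxide (THF solution), −78 → 0 °C
Reagents that add atoms: ethylene oxide (oxirane), C1CO1
Why: Bromine–lithium exchange followed by ring-opening of the epoxide by the aryllithium should attach the two-carbon chain (future C4 and C3) to C4a.

**Step 8**
Reactants: 13 2-{2,4-bis[(triisopropylsilyl)oxy]phenyl}ethan-1-ol
Product: 14 2-{2,4-bis[(triisopropylsilyl)oxy]phenyl}ethyl N,N-diisopropylcarbamate
Conditions: CbCl, Et3N, CH2Cl2, reflux
Reagents that add atoms: N,N-diisopropylcarbamoyl chloride, CC(C)N(C(C)C)C(Cl)=O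
Why: Carbamoylation (acyl substitution at the carbamoyl chloride) installs the hindered carbamate that directs α-lithiation and later serves as the leaving group.

**Step 9**
Reactants: 14 2-{2,4-bis[(triisopropylsilyl)oxy]phenyl}ethyl N,N-diisopropylcarbamate; 9 2-[2-methoxy-3,4-bis(methoxymethoxy)-5-(2-methylbut-3-en-2-yl)phenyl]-4,4,5,5-tetramethyl-1,3,2-dioxaborolane
Product: 17 2-[(1R)-2-ArA-1-ArB-ethyl]-4,4,5,5-tetramethyl-1,3,2-dioxaborolane, via lithiated carbamate 15 (not isolated), via boronate complex 16 (not isolated)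
Conditions: 14, s-BuLi, (−)-sparteine, Et2O, −78 °C, 5 h; add 9, −78 °C, 1 h; then reflux, 12 h
Reagents that add atoms: none
Why: s-BuLi/(−)-sparteine should remove the pro-S α-proton of 14 (carbamate-directed deprotonation) to give the configurationally stable (S)-organolithium 15, which attacks the boron of 9 with retention to give boronate 16; on warming, the ring-B aryl group migrates from boron to C3 antiperiplanar to the departing carbamate (1,2-metallate rearrangement, inversion at carbon), forming the C3–C1′ bond and boronic ester 17. The closest known reaction type is the lithiation–borylation of primary alkyl N,N-diisopropylcarbamates with aryl pinacol boronic esters. No ring is closed in this step. The new stereocentre C3 is controlled by the reagent alone: the chiral diamine fixes the configuration of 15 and the retention/inversion sequence is stereospecific, so (−)-sparteine should lead to 1R in 17, which becomes 3R in the target. The step needs lithiation α to the carbamate oxygen rather than benzylic or ring metalation or attack at silicon, which the directing carbamate, the low temperature and the bulky TIPS ethers should secure, and it needs irreversible formation of 16 before migration, which an unhindered primary carbanion and a mono-ortho-substituted aryl boronate should allow. The MOM ethers and the terminal alkene of 9 are inert to the carbanion.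

**Step 10**
Reactants: 17 2-[(1R)-2-ArA-1-ArB-ethyl]-4,4,5,5-tetramethyl-1,3,2-dioxaborolane
Product: 20 (2R)-3-ArA-2-ArB-propan-1-ol, via chloromethyl boronate complex 18 (not isolated), via homologated boronic ester 19 (not isolated)
Conditions: BrCH2Cl, n-BuLi, THF, −78 °C → rt; then 30% aq. H2O2, 2 M NaOH, 0 °C
Reagents that add atoms: bromochloromethane, ClCBr; hydrogen peroxide, OO
Why: Matteson homologation (chloromethyllithium adds to boron and the benzylic carbon migrates with retention, displacing chloride) inserts C2, and oxidation of the primary C–B bond gives the alcohol without touching C3.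

**Step 11**
Reactants: 20 (2R)-3-ArA-2-ArB-propan-1-ol
Product: 21 (2R)-3-ArA-2-ArB-propyl methanesulfonate
Conditions: MsCl, Et3N, CH2Cl2, 0 °C
Reagents that add atoms: methanesulfonyl chloride, CS(Cl)(=O)=O
Why: Sulfonylation of the primary alcohol turns C2–O into a leaving group under conditions that leave the silyl ethers, MOM ethers and alkene untouched.

**Step 12**
Reactants: 21 (2R)-3-ArA-2-ArB-propyl methanesulfonate
Product: 23 (3R)-3-[2-methoxy-3,4-bis(methoxymethoxy)-5-(2-methylbut-3-en-2-yl)phenyl]-3,4-dihydro-2H-chromen-7-ol, via bis(phenoxide) 22 (not isolated)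
Conditions: TBAF, THF (0.02 M), 0 °C → rt, Ar; aqueous work-up
Reagents that add atoms: none
Why: Fluoride cleaves both aryl silyl ethers and the ortho-phenoxide should close the pyran ring by 6-exo-tet intramolecular Williamson etherification at C2, while ring B stays as neutral MOM ethers and so can neither participate as a phenoxide nor be oxidised.

**Step 13**
Reactants: 23 (3R)-3-[2-methoxy-3,4-bis(methoxymethoxy)-5-(2-methylbut-3-en-2-yl)phenyl]-3,4-dihydro-2H-chromen-7-ol
Product: 24 4-[(3R)-7-hydroxy-3,4-dihydro-2H-chromen-3-yl]-3-methoxy-6-(2-methylbut-3-en-2-yl)benzene-1,2-diol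
Conditions: HCl (1.25 M in MeOH), rt → 40 °C, Ar
Reagents that add atoms: none
Why: Acid-catalysed acetal cleavage in methanol should remove both MOM groups with formaldehyde trapped as dimethoxymethane, and the vinyl group on a quaternary carbon should not be protonated by dilute methanolic HCl at this temperature.

**Compound list**
1 | 2-hydroxy-6-methoxybenzaldehyde | COc1cccc(O)c1C=O | starting material
2 | 2-methoxy-6-[(3-methylbut-2-en-1-yl)oxy]benzaldehyde | COc1cccc(OCC=C(C)C)c1C=O | intermediate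
3 | 2-methoxy-5-(2-methylbut-3-en-2-yl)-6-oxocyclohexa-1,3-diene-1-carbaldehyde (ortho-dienone, racemic) | COC1=C(C=O)C(=O)C(C(C)(C)C=C)C=C1 | intermediate
4 | 2-hydroxy-6-methoxy-3-(2-methylbut-3-en-2-yl)benzaldehyde | COc1ccc(C(C)(C)C=C)c(O)c1C=O | intermediate
5 | 2-hydroxy-6-methoxy-3-(2-methylbut-3-en-2-yl)phenyl formate | COc1ccc(C(C)(C)C=C)c(O)c1OC=O | intermediate
6 | 3-methoxy-6-(2-methylbut-3-en-2-yl)benzene-1,2-diol | COc1ccc(C(C)(C)C=C)c(O)c1O | intermediate
7 | 1-methoxy-2,3-bis(methoxymethoxy)-4-(2-methylbut-3-en-2-yl)benzene | COc1ccc(C(C)(C)C=C)c(OCOC)c1OCOC | intermediate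
8 | [2-methoxy-3,4-bis(methoxymethoxy)-5-(2-methylbut-3-en-2-yl)phenyl]lithium | COc1c([Li])cc(C(C)(C)C=C)c(OCOC)c1OCOC | intermediate
9 | 2-[2-methoxy-3,4-bis(methoxymethoxy)-5-(2-methylbut-3-en-2-yl)phenyl]-4,4,5,5-tetramethyl-1,3,2-dioxaborolane | COc1c(B2OC(C)(C)C(C)(C)O2)cc(C(C)(C)C=C)c(OCOC)c1OCOC | intermediate
10 | 4-bromobenzene-1,3-diol | Oc1ccc(Br)c(O)c1 | starting material
11 | 1-bromo-2,4-bis[(triisopropylsilyl)oxy]benzene | CC(C)[Si](Oc1ccc(Br)c(O[Si](C(C)C)(C(C)C)C(C)C)c1)(C(C)C)C(C)C | intermediate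
12 | {2,4-bis[(triisopropylsilyl)oxy]phenyl}lithium | [Li]c1ccc(O[Si](C(C)C)(C(C)C)C(C)C)cc1O[Si](C(C)C)(C(C)C)C(C)C | intermediate
13 | 2-{2,4-bis[(triisopropylsilyl)oxy]phenyl}ethan-1-ol | OCCc1ccc(O[Si](C(C)C)(C(C)C)C(C)C)cc1O[Si](C(C)C)(C(C)C)C(C)C | intermediate
14 | 2-{2,4-bis[(triisopropylsilyl)oxy]phenyl}ethyl N,N-diisopropylcarbamate | CC(C)N(C(C)C)C(=O)OCCc1ccc(O[Si](C(C)C)(C(C)C)C(C)C)cc1O[Si](C(C)C)(C(C)C)C(C)C | intermediate
15 | [(1S)-2-{2,4-bis[(triisopropylsilyl)oxy]phenyl}-1-[(diisopropylcarbamoyl)oxy]ethyl]lithium (as its (−)-sparteine complex) | CC(C)N(C(C)C)C(=O)O[C@@H]([Li])Cc1ccc(O[Si](C(C)C)(C(C)C)C(C)C)cc1O[Si](C(C)C)(C(C)C)C(C)C | intermediate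
16 | lithium [(1S)-2-{2,4-bis[(triisopropylsilyl)oxy]phenyl}-1-[(diisopropylcarbamoyl)oxy]ethyl][2-methoxy-3,4-bis(methoxymethoxy)-5-(2-methylbut-3-en-2-yl)phenyl](pinacolato)borate | [Li+].CC(C)N(C(C)C)C(=O)O[C@@H]([B-]1(c2cc(C(C)(C)C=C)c(OCOC)c(OCOC)c2OC)OC(C)(C)C(C)(C)O1)Cc1ccc(O[Si](C(C)C)(C(C)C)C(C)C)cc1O[Si](C(C)C)(C(C)C)C(C)C | intermediate
17 | 2-[(1R)-2-{2,4-bis[(triisopropylsilyl)oxy]phenyl}-1-[2-methoxy-3,4-bis(methoxymethoxy)-5-(2-methylbut-3-en-2-yl)phenyl]ethyl]-4,4,5,5-tetramethyl-1,3,2-dioxaborolane | COc1c([C@@H](Cc2ccc(O[Si](C(C)C)(C(C)C)C(C)C)cc2O[Si](C(C)C)(C(C)C)C(C)C)B2OC(C)(C)C(C)(C)O2)cc(C(C)(C)C=C)c(OCOC)c1OCOC | intermediate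
18 | lithium (chloromethyl)[(1R)-2-{2,4-bis[(triisopropylsilyl)oxy]phenyl}-1-[2-methoxy-3,4-bis(methoxymethoxy)-5-(2-methylbut-3-en-2-yl)phenyl]ethyl](pinacolato)borate | [Li+].COc1c([C@@H](Cc2ccc(O[Si](C(C)C)(C(C)C)C(C)C)cc2O[Si](C(C)C)(C(C)C)C(C)C)[B-]2(CCl)OC(C)(C)C(C)(C)O2)cc(C(C)(C)C=C)c(OCOC)c1OCOC | intermediate
19 | 2-[(2R)-3-{2,4-bis[(triisopropylsilyl)oxy]phenyl}-2-[2-methoxy-3,4-bis(methoxymethoxy)-5-(2-methylbut-3-en-2-yl)phenyl]propyl]-4,4,5,5-tetramethyl-1,3,2-dioxaborolane | COc1c([C@@H](Cc2ccc(O[Si](C(C)C)(C(C)C)C(C)C)cc2O[Si](C(C)C)(C(C)C)C(C)C)CB2OC(C)(C)C(C)(C)O2)cc(C(C)(C)C=C)c(OCOC)c1OCOC | intermediate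
20 | (2R)-3-{2,4-bis[(triisopropylsilyl)oxy]phenyl}-2-[2-methoxy-3,4-bis(methoxymethoxy)-5-(2-methylbut-3-en-2-yl)phenyl]propan-1-ol | COc1c([C@@H](Cc2ccc(O[Si](C(C)C)(C(C)C)C(C)C)cc2O[Si](C(C)C)(C(C)C)C(C)C)CO)cc(C(C)(C)C=C)c(OCOC)c1OCOC | intermediate
21 | (2R)-3-{2,4-bis[(triisopropylsilyl)oxy]phenyl}-2-[2-methoxy-3,4-bis(methoxymethoxy)-5-(2-methylbut-3-en-2-yl)phenyl]propyl methanesulfonate | COc1c([C@@H](Cc2ccc(O[Si](C(C)C)(C(C)C)C(C)C)cc2O[Si](C(C)C)(C(C)C)C(C)C)COS(C)(=O)=O)cc(C(C)(C)C=C)c(OCOC)c1OCOC | intermediate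
22 | bis(tetrabutylammonium) 4-[(2R)-3-(methanesulfonyloxy)-2-[2-methoxy-3,4-bis(methoxymethoxy)-5-(2-methylbut-3-en-2-yl)phenyl]propyl]benzene-1,3-diolate | COc1c([C@@H](Cc2ccc([O-])cc2[O-])COS(C)(=O)=O)cc(C(C)(C)C=C)c(OCOC)c1OCOC.CCCC[N+](CCCC)(CCCC)CCCC.CCCC[N+](CCCC)(CCCC)CCCC | intermediate
23 | (3R)-3-[2-methoxy-3,4-bis(methoxymethoxy)-5-(2-methylbut-3-en-2-yl)phenyl]-3,4-dihydro-2H-chromen-7-ol | COc1c([C@@H]2COc3cc(O)ccc3C2)cc(C(C)(C)C=C)c(OCOC)c1OCOC | intermediate
24 | 4-[(3R)-7-hydroxy-3,4-dihydro-2H-chromen-3-yl]-3-methoxy-6-(2-methylbut-3-en-2-yl)benzene-1,2-diol | C=CC(C)(C)c1cc([C@@H]2COc3cc(O)ccc3C2)c(OC)c(O)c1O | target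

**Step count and risks**

Total step count: 13. Longest linear sequence: 10 steps (steps 1–5, then 9–13).

Step 9. What may go wrong: boronate formation between the bulky diamine-bound carbanion and the ortho-methoxy aryl boronate may be incomplete or reversible, the carbanion may be lost by silyl migration from the ortho-OTIPS group, and enantiomeric purity may erode. The fallback replaces reagent control by substrate control through a chiral diol on boron; it sets out from 11 and 7 and comes back at 20. Aryllithium 12 (from 11 as in step 7) is added to the (chloromethyl)boronic ester of (R,R)-1,2-dicyclohexylethane-1,2-diol (DICHED) to give (4R,5R)-2-{2,4-bis[(triisopropylsilyl)oxy]benzyl}-4,5-dicyclohexyl-1,3,2-dioxaborolane F1. Matteson homologation with LiCHCl2/ZnCl2 (−100 °C → rt) should give the (1S)-1-chloro-2-arylethyl boronic ester F2 (configuration assigned from the usual sense of induction by (R,R)-diols). Aryllithium 8 (from 7 as in step 5) adds to boron and displaces chloride with inversion to give the (1R)-boronic ester F3, the DICHED analogue of 17. Homologation with chloromethyllithium gives the (2R)-propylboronic ester F4, and alkaline hydrogen peroxide then gives 20.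

Step 2. What may go wrong: Claisen–Cope migration to the free para position, further reaction of the ortho-(1,1-dimethylallyl)phenol (abnormal Claisen, cyclisation onto the alkene), or loss of the prenyl group. The fallback makes the 1,1-dimethylallyl group by cross-coupling instead of rearrangement; it sets out from 1 and comes back at 7. Dakin oxidation of 1 gives 3-methoxybenzene-1,2-diol F5, and MOMCl/NaH gives 1-methoxy-2,3-bis(methoxymethoxy)benzene F6. Lithiation ortho to the OMOM group (a stronger director than OMe) and quenching with 1,2-dibromoethane gives 1-bromo-4-methoxy-2,3-bis(methoxymethoxy)benzene F7. A ligand-controlled γ-selective Suzuki–Miyaura coupling of F7 with 3-methylbut-2-en-1-ylboronic acid pinacol ester (Pd/bulky biarylphosphine, K3PO4) should then give 7.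

Step 5. What may go wrong: deprotonation next to the weakly directing, flanked methoxy group may be slow or incomplete, and the base may be consumed elsewhere. The fallback uses electrophilic halogenation and halogen–metal exchange; it sets out from 7 and comes back at 9 through 8. NBS in MeCN at 0 °C should brominate C1′ (para to the 4′-OMOM group and ortho to OMe; C6′ is shielded by the tert-alkyl group) to give 1-bromo-2-methoxy-3,4-bis(methoxymethoxy)-5-(2-methylbut-3-en-2-yl)benzene F8. Bromine–lithium exchange (n-BuLi, THF, −78 °C) gives 8, which is borylated to 9 as in step 5.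

**Further compounds**
F1 | step 9 | (4R,5R)-2-{2,4-bis[(triisopropylsilyl)oxy]benzyl}-4,5-dicyclohexyl-1,3,2-dioxaborolane | CC(C)[Si](Oc1ccc(CB2O[C@H](C3CCCCC3)[C@@H](C3CCCCC3)O2)c(O[Si](C(C)C)(C(C)C)C(C)C)c1)(C(C)C)C(C)C
F2 | step 9 | (4R,5R)-2-[(1S)-1-chloro-2-{2,4-bis[(triisopropylsilyl)oxy]phenyl}ethyl]-4,5-dicyclohexyl-1,3,2-dioxaborolane | CC(C)[Si](Oc1ccc(C[C@@H](Cl)B2O[C@H](C3CCCCC3)[C@@H](C3CCCCC3)O2)c(O[Si](C(C)C)(C(C)C)C(C)C)c1)(C(C)C)C(C)C
F3 | step 9 | (4R,5R)-2-[(1R)-2-{2,4-bis[(triisopropylsilyl)oxy]phenyl}-1-[2-methoxy-3,4-bis(methoxymethoxy)-5-(2-methylbut-3-en-2-yl)phenyl]ethyl]-4,5-dicyclohexyl-1,3,2-dioxaborolane | COc1c([C@@H](Cc2ccc(O[Si](C(C)C)(C(C)C)C(C)C)cc2O[Si](C(C)C)(C(C)C)C(C)C)B2O[C@H](C3CCCCC3)[C@@H](C3CCCCC3)O2)cc(C(C)(C)C=C)c(OCOC)c1OCOC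
F4 | step 9 | (4R,5R)-2-[(2R)-3-{2,4-bis[(triisopropylsilyl)oxy]phenyl}-2-[2-methoxy-3,4-bis(methoxymethoxy)-5-(2-methylbut-3-en-2-yl)phenyl]propyl]-4,5-dicyclohexyl-1,3,2-dioxaborolane | COc1c([C@@H](Cc2ccc(O[Si](C(C)C)(C(C)C)C(C)C)cc2O[Si](C(C)C)(C(C)C)C(C)C)CB2O[C@H](C3CCCCC3)[C@@H](C3CCCCC3)O2)cc(C(C)(C)C=C)c(OCOC)c1OCOC
F5 | step 2 | 3-methoxybenzene-1,2-diol | COc1cccc(O)c1O
F6 | step 2 | 1-methoxy-2,3-bis(methoxymethoxy)benzene | COCOc1cccc(OC)c1OCOC
F7 | step 2 | 1-bromo-4-methoxy-2,3-bis(methoxymethoxy)benzene | COCOc1c(Br)ccc(OC)c1OCOC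
F8 | step 5 | 1-bromo-2-methoxy-3,4-bis(methoxymethoxy)-5-(2-methylbut-3-en-2-yl)benzene | COc1c(Br)cc(C(C)(C)C=C)c(OCOC)c1OCOC
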